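**Retrosynthetic overview**

- The strategy rests on the 1,1-dimethylallyl group on the pyrrole-ring nitrogen N1 of each indole, and within it the C–C bond between the quaternary carbon on N1 and the vinyl CH carbon.
- Each vinyl group of Polonidine A (12) is traced back to a CH2CH2CO2H arm, so that 12 comes from diacid 10 by twofold decarboxylative desaturation, and 10 from diester 7.
- The quaternary-carbon-to-CH2 bond of each arm in 7 is cut to a tertiary radical next to N1, generated from an N-isopropenyl group of 4, and one molecule of methyl acrylate (5) per arm.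
- Compound 4 comes from commercial 3,3'-diindolylmethane (1) and two molecules of 2-bromopropene (2) by twofold copper-catalysed N-alkenylation.
- No ring is formed: both indoles and the C3–CH2–C3' bridge are bought with 1. The target has no stereocentre, and every step is run on both halves at once.

Key step: step 2

**Route**

Step 1
Reactants: 1 3,3'-diindolylmethane; 2 2-bromopropene
Product: 4 bis[1-(prop-1-en-2-yl)-1H-indol-3-yl]methane, via mono-N-isopropenyl diindolylmethane 3 (not isolated)
Conditions: CuI (20 mol%), trans-N,N'-dimethylcyclohexane-1,2-diamine (40 mol%), K3PO4 (4 equiv), 2 (6 equiv), toluene, sealed tube, 110 °C, Ar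
Reagents that add atoms: second equivalent of 2-bromopropene, C=C(C)Br
Why: Goldberg-type (Ullmann) copper-catalysed N-alkenylation, in which the diamine-ligated monovalent copper indolide should couple with one molecule of the alkenyl bromide at each nitrogen (two molecules in all), nitrogen being the only nucleophilic site left because C3 of each indole is substituted; the sealed vessel keeps the volatile bromide in solution.

Step 2
Reactants: 4 bis[1-(prop-1-en-2-yl)-1H-indol-3-yl]methane; 5 methyl acrylate
Product: 7 dimethyl 4,4'-[methylenebis(indole-3,1-diyl)]bis(4-methylpentanoate), via monoadduct ester 6 (not isolated)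
Conditions: Fe(acac)3 (30 mol% per N-alkene), PhSiH3 (5 equiv), Na2HPO4 (2 equiv), 5 (6 equiv, added in portions), EtOH/(CH2OH)2 5:1, 60 °C, Ar
Reagents that add atoms: second equivalent of methyl acrylate, C=CC(=O)OC
Why: An iron hydride formed from Fe(acac)3, PhSiH3 and ethanol should pass a hydrogen atom to the terminal CH2 of each of the two N-isopropenyl groups, leaving a tertiary radical on the carbon bound to N1; each such radical is nucleophilic and adds to the β-carbon of one molecule of methyl acrylate (two molecules are taken up in all, the first giving 6 and the second 7), and the α-ester radical is then reduced by divalent iron and protonated by ethanol, which returns trivalent iron to the cycle. The closest known reaction type is the iron-mediated hydrogen-atom-transfer reductive cross-coupling (radical Giese addition) of heteroatom-substituted donor olefins such as enol ethers and enamides with acrylates; the N-alkenylindole is a further nitrogen-substituted donor of the enamide kind. No ring closes and no stereocentre arises, since each new quaternary carbon carries two methyl groups. The step needs hydrogen-atom delivery to the N-alkene in the Markovnikov sense (not to the acrylate or to the indole C2=C3 bond), and capture of the tertiary radical by acrylate before it is reduced to an N-isopropyl group. The electron-rich 1,1-disubstituted alkene is the best hydrogen-atom acceptor present, the aromatic C2=C3 bonds are inert, and the polarity match between the donor radical and the electron-poor acceptor, together with excess acrylate, favours C–C bond formation. The early transition state of radical addition should tolerate the crowding at the N-bound carbon that would stop an ionic substitution there, and the phosphate buffer guards the N-alkenyl groups against acid-promoted solvolysis.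

Step 3
Reactants: 7 dimethyl 4,4'-[methylenebis(indole-3,1-diyl)]bis(4-methylpentanoate)
Product: 10 4,4'-[methylenebis(indole-3,1-diyl)]bis(4-methylpentanoic acid), via monoester lithium carboxylate 8 (not isolated), via dilithium dicarboxylate 9 (not isolated)
Conditions: LiOH·H2O (6 equiv), THF/MeOH/H2O 3:1:1, 40 °C; then 1 M HCl, 0 °C, to pH 4
Reagents that add atoms: lithium hydroxide, [Li+].[OH-]
Why: Ordinary saponification (BAc2) of two unhindered methyl esters; the indoles and the N–C(tertiary) bonds are inert to hydroxide, and the acidification is kept cold and mild so that the N-tert-alkyl groups are not ionised.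

Step 4
Reactants: 10 4,4'-[methylenebis(indole-3,1-diyl)]bis(4-methylpentanoic acid)
Product: 12 Polonidine A, via monoalkene monoacid 11 (not isolated)
Conditions: 9-(2-chlorophenyl)acridine (20 mol%), Co(dmgH)2(py)Cl (10 mol%), CH2Cl2/MeCN 2:1, 400 nm LED, 25 °C, Ar
Reagents that add atoms: none
Why: Acridine/cobaloxime dual-catalytic dehydrodecarboxylation, in which proton-coupled electron transfer within the photoexcited acridine–carboxylic acid complex releases CO2 and a primary radical at each chain end, the divalent cobalt form of the cobaloxime removes the only β-hydrogen available (on the CH2 next to the quaternary carbon) to give the terminal alkene, and H2 is evolved; the quaternary allylic carbon rules out migration of the double bond.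

**Compound list**

1 | 3,3'-diindolylmethane | C(c1c[nH]c2ccccc12)c1c[nH]c2ccccc12 | starting material
2 | 2-bromopropene | C=C(C)Br | starting material
3 | 3-(1H-indol-3-ylmethyl)-1-(prop-1-en-2-yl)-1H-indole | C=C(C)n1cc(Cc2c[nH]c3ccccc23)c2ccccc21 | intermediate
4 | bis[1-(prop-1-en-2-yl)-1H-indol-3-yl]methane | C=C(C)n1cc(Cc2cn(C(C)=C)c3ccccc23)c2ccccc21 | intermediate
5 | methyl acrylate | C=CC(=O)OC | starting material
6 | methyl 4-methyl-4-[3-({1-(prop-1-en-2-yl)-1H-indol-3-yl}methyl)-1H-indol-1-yl]pentanoate | COC(=O)CCC(C)(C)n1cc(Cc2cn(C(C)=C)c3ccccc23)c2ccccc21 | intermediate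
7 | dimethyl 4,4'-[methylenebis(indole-3,1-diyl)]bis(4-methylpentanoate) | COC(=O)CCC(C)(C)n1cc(Cc2cn(C(C)(C)CCC(=O)OC)c3ccccc23)c2ccccc21 | intermediate
8 | lithium 4-[3-({1-(5-methoxy-2-methyl-5-oxopentan-2-yl)-1H-indol-3-yl}methyl)-1H-indol-1-yl]-4-methylpentanoate | [Li+].COC(=O)CCC(C)(C)n1cc(Cc2cn(C(C)(C)CCC(=O)[O-])c3ccccc23)c2ccccc21 | intermediate
9 | dilithium 4,4'-[methylenebis(indole-3,1-diyl)]bis(4-methylpentanoate) | [Li+].[Li+].[O-]C(=O)CCC(C)(C)n1cc(Cc2cn(C(C)(C)CCC(=O)[O-])c3ccccc23)c2ccccc21 | intermediate
10 | 4,4'-[methylenebis(indole-3,1-diyl)]bis(4-methylpentanoic acid) | OC(=O)CCC(C)(C)n1cc(Cc2cn(C(C)(C)CCC(=O)O)c3ccccc23)c2ccccc21 | intermediate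
11 | 4-methyl-4-[3-({1-(2-methylbut-3-en-2-yl)-1H-indol-3-yl}methyl)-1H-indol-1-yl]pentanoic acid | C=CC(C)(C)n1cc(Cc2cn(C(C)(C)CCC(=O)O)c3ccccc23)c2ccccc21 | intermediate
12 | Polonidine A, bis[1-(2-methylbut-3-en-2-yl)-1H-indol-3-yl]methane | C=CC(C)(C)n1cc(Cc2cn(C(C)(C)C=C)c3ccccc23)c2ccccc21 | target

**Step count**

Total steps: 4. Longest linear sequence: 4.

**Steps most likely to fail**

1. Step 2. The tertiary N-bound radical may be reduced before it meets the acceptor, which amounts to hydrogenation of the N-alkene to an N-isopropyl group. The acrylate may also be consumed by its own reduction or oligomerisation, so that the second arm fails to couple. Fallback: setting out from 1, both N–H sites would be tert-prenylated directly by the known palladium-mediated N–H/allylic C–H coupling of 3-substituted indoles with 2-methyl-2-butene (Pd(OAc)2, Cu(OAc)2, AgOTf, MeCN, 35 °C). The mono-N-(2-methylbut-3-en-2-yl) compound F1 should react on under the same conditions. This fallback comes back to the route at 12, so that steps 3 and 4 are not needed.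

2. Step 4. The electron-rich bis(indolyl)methane may degrade under irradiation, the primary radical may close onto C2 of its own indole (5-exo) before cobalt intercepts it, or the reaction may stall after one arm. Fallback: setting out from 10, the acid would be esterified with N-hydroxypyridine-2-thione (DCC, DMAP, CH2Cl2, 0 °C, dark) to the bis-Barton ester F2. Visible-light photolysis of F2 in the presence of a large excess of PhSeSePh should give bis(phenylselenide) F3 by Barton decarboxylative selenation, the high diselenide concentration trapping the radical faster than it can cyclise. Oxidation with mCPBA (one equivalent per selenium, CH2Cl2, −78 °C) would give bis-selenoxide F4. Warming F4 with iPr2NH should bring about thermal syn-elimination of both selenoxides, coming back to the route at 12.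

3. Step 1. The second N–H may couple slowly, the volatile bromide may be lost, and the copper-bound indolide may be oxidised at the bridging CH2. Fallback: setting out from 1, twofold N-alkylation with methyl 2-bromopropanoate (NaH, DMF, 0 °C) should give dimethyl 2,2'-[methylenebis(indole-3,1-diyl)]dipropanoate F5 as a mixture of stereoisomers. Reduction with LiAlH4 (THF, 0 °C) would give diol F6, and MsCl/Et3N the dimesylate F7. E2 elimination of F7 with KOtBu (THF, 0 °C to rt) removes the N–CH hydrogen and destroys both stereocentres, coming back to the route at 4.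

**Further compounds**

F1 | step 2 | 3-(1H-indol-3-ylmethyl)-1-(2-methylbut-3-en-2-yl)-1H-indole | C=CC(C)(C)n1cc(Cc2c[nH]c3ccccc23)c2ccccc21
F2 | step 4 | bis(2-thioxopyridin-1(2H)-yl) 4,4'-[methylenebis(indole-3,1-diyl)]bis(4-methylpentanoate) | S=c1ccccn1OC(=O)CCC(C)(C)n1cc(Cc2cn(C(C)(C)CCC(=O)On3ccccc3=S)c3ccccc23)c2ccccc21
F3 | step 4 | bis{1-[2-methyl-4-(phenylselanyl)butan-2-yl]-1H-indol-3-yl}methane | c1ccccc1[Se]CCC(C)(C)n1cc(Cc2cn(C(C)(C)CC[Se]c3ccccc3)c3ccccc23)c2ccccc21
F4 | step 4 | bis{1-[2-methyl-4-(phenylseleninyl)butan-2-yl]-1H-indol-3-yl}methane | O=[Se](c1ccccc1)CCC(C)(C)n1cc(Cc2cn(C(C)(C)CC[Se](=O)c3ccccc3)c3ccccc23)c2ccccc21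
F5 | step 1 | dimethyl 2,2'-[methylenebis(indole-3,1-diyl)]dipropanoate (mixture of stereoisomers) | COC(=O)C(C)n1cc(Cc2cn(C(C)C(=O)OC)c3ccccc23)c2ccccc21
F6 | step 1 | 2,2'-[methylenebis(indole-3,1-diyl)]bis(propan-1-ol) (mixture of stereoisomers) | OCC(C)n1cc(Cc2cn(C(C)CO)c3ccccc23)c2ccccc21
F7 | step 1 | 2,2'-[methylenebis(indole-3,1-diyl)]bis(propane-2,1-diyl) dimethanesulfonate (mixture of stereoisomers) | CS(=O)(=O)OCC(C)n1cc(Cc2cn(C(C)COS(C)(=O)=O)c3ccccc23)c2ccccc21
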